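3 questions stand on this flask, and two of them, the excess and the pace, hang on one ratio of concentrations, so you look at that ratio before any rate.

in all of them: G 20 mM; X 20 mM

| run | L | J | remark | time |
|---|---|---|---|---|
| gamma | 44 mM (fed, over 8.0 min) | 1.7 mM | run made earlier |  |
| flask | 44.0 mM (fed, over 8.0 min) | 3.4 mM |  | 50 h |

- gamma (time / h: E / %, Z / %, G / %): 1.33: 19.8, 6.1, 36.6; 3.00: 23.7, 7.5, 34.1; 6.00: 25.7, 8.2, 32.5; 15.0: 30.2, 9.7, 29.5

(standard deviation of a reading: 0.3 percentage points)

- J is single-handed; G and X are mirror images of each other, charged as a racemate, each of them at the stated concentration
- on the list of suspects stand: L + J + G -> J + E; L + J + X -> J + Z; G <-> X; J <-> D; 2 J -> Q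
- an excess is the difference of the two amounts in percent of their sum
- an excess is below zero if the other one leads
- no earlier run changes the charge of J; that part of a forecast is a guess

- E and Z together, in percent of the G and X charged together, at 50 h
- excess of E over Z in the product at 50 h
- whether the exchange between G and X keeps pace with the reaction: how far the product's excess at 50 h gets from its value without exchange to its value with instant exchange (above 80 % keeps pace, below 20 % hardly takes part, else lags behind)

On the suspect steps, the rates of E and Z both carry c_L and c_J, so these divide out and E grows against Z as s times c_G/c_X, with s the selectivity factor. An error in the dosing or in the time allowed therefore hardly moves the excess. What you must know well is whether c_G/c_X stays at one, and then s.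

At 15.0 h of the gamma run, E and G together hold 59.7 %, more than the half charged as G, so X has been crossing into G. An error in s goes straight into the excess, so s has to be read with care: the first reading gives an excess of 52.9 % and the last 51.4 %, each carrying the scatter of its readings. Pooling the four readings, I read s as 3.16, and the level-pair excess, s less one over s plus one, the excess of product formed while G and X stand equal, as 51.9 %. The yield is different, since it carries c_J, and no earlier run changes the charge of J.

The forecast gives 73 %, 51 % and keeps pace, taking as its guess on J: “Doubling J (an assumed first-order effect) doubles the integrated rate”.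

The flask gives 68.0 %, 50.5 % and keeps pace, at 94 % of the way.

    L + J + G → J + E (k = 230 M⁻² min⁻¹)
    L + J + X → J + Z (k = 73.0 M⁻² min⁻¹)
    G ⇌ X (k = 0.0580 min⁻¹)
    J ⇌ D (K = 29.0, k = 0.0170 min⁻¹)
    2 J → Q (k = 3.90 M⁻¹ min⁻¹)

At 50.0 h in this flask, the forward exchange half-life of G is 0.20 h, far shorter than the 130 h half-life of L by the step to E. G and X stand level at 16.0 % and 16.0 %, and the excess lies 1.4 percentage points below the level-pair excess. For the neighbour with 18 mM of L, c_L divides out and the reckoning again gives 51.9 %; computed, it reaches 51.3 % at a yield of 33.8 %, half of this flask's.

The runs come from a simulation for an exercise.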